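**Retrosynthetic overview**

- 21 ⇐ 20 (six aryl methyl ethers removed last) ⇐ 17 + 18 (C5 styryl by Horner–Wadsworth–Emmons olefination, C6–OH carried as its tosylate) ⇐ 15 (C5 ester taken to the aldehyde).
- Ring A of 15 is made last. If ring B is read as a 2,3-dihydrofuran, the C3a–C7a bond is an enol ether C=C, and C4–C5(CO2Me)–C6(O)–C7 is the diene of a 4-tosyloxy-2-pyrone-5-carboxylate. Pyrone (4+2) addition forms C3a–C4 and C7–C7a, CO2 leaves, and DDQ removes the two ring-fusion hydrogens.
- Dihydrofuran 8 (ring B, made first) ⇐ enol ether ring-closing metathesis of the O-vinyl ether of anti alcohol 6 ⇐ catalytic enantioselective (E)-cinnamylboration of veratraldehyde, which sets C2 and C3 together.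
- Pyrone 12 ⇐ dimethyl 3-oxopentanedioate, trimethyl orthoformate, TsCl.
- Ring order: ring B (step 5), then ring A (step 8); the three aryl rings are bought.

Key step: step 8

Remark: benzofuran numbering is used; ring A is the benzo ring (C3a to C7a), ring B is the oxygen ring (O1, C2, C3, C3a, C7a).
Remark (assumption): the ring-fusion and bridgehead centres of 13 and 14 are transient, should form as a mixture of cis-fused isomers and are erased in 15; their SMILES fix only C2 and C3.
Remark (assumption): (S)-TRIP is written in step 3 by analogy with the reported facial sense of this acid in allylborations of aryl aldehydes; the antipodal acid would be used if the sense proved opposite.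

**Route**

Step 1
Reactants: 1 3,5-dimethoxybenzaldehyde
Product: 2 rac-1-(3,5-dimethoxyphenyl)prop-2-en-1-ol
Conditions: CH2=CHMgBr, THF, 0 °C; aq NH4Cl
Reagents that add atoms: vinylmagnesium bromide, C=C[Mg]Br
Why: Grignard 1,2-addition to a non-enolisable aryl aldehyde; the racemic carbinol centre is erased in step 2.

Step 2
Reactants: 2 rac-1-(3,5-dimethoxyphenyl)prop-2-en-1-ol
Product: 3 2-[(2E)-3-(3,5-dimethoxyphenyl)prop-2-en-1-yl]-4,4,5,5-tetramethyl-1,3,2-dioxaborolane
Conditions: B2pin2, Pd(MeCN)4(BF4)2 (5 mol%), TsOH·H2O (5 mol%), DMSO/MeOH, 50 °C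
Reagents that add atoms: bis(pinacolato)diboron, CC1(C)OB(OC1(C)C)B1OC(C)(C)C(C)(C)O1
Why: Palladium-catalysed borylation of an allylic alcohol through a π-allylpalladium intermediate, in which boron is delivered to the unsubstituted terminus and the conjugated linear (E)-allylboronate results.

Step 3
Reactants: 3 2-[(2E)-3-(3,5-dimethoxyphenyl)prop-2-en-1-yl]-4,4,5,5-tetramethyl-1,3,2-dioxaborolane; 4 3,4-dimethoxybenzaldehyde (veratraldehyde)
Product: 6 (1S,2R)-1-(3,4-dimethoxyphenyl)-2-(3,5-dimethoxyphenyl)but-3-en-1-ol (anti), via pinacol borate ester 5 (not isolated)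
Conditions: (S)-TRIP [(S)-3,3'-bis(2,4,6-triisopropylphenyl)-1,1'-binaphthyl-2,2'-diyl hydrogen phosphate] (5 mol%), 4 Å MS, PhMe, −30 °C; aqueous work-up
Reagents that add atoms: none
Why: Chiral phosphoric acid-catalysed allylboration through a closed chair transition state, in which the (E)-boronate places both aryl groups equatorial to give the anti C1/C2 pair and the acid, hydrogen-bonded to the boronate oxygen and the formyl hydrogen, selects the aldehyde face to set C1 as S and hence C2 as R.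

Step 4
Reactants: 6 (1S,2R)-1-(3,4-dimethoxyphenyl)-2-(3,5-dimethoxyphenyl)but-3-en-1-ol
Product: 7 4-[(1S,2R)-2-(3,5-dimethoxyphenyl)-1-(ethenyloxy)but-3-en-1-yl]-1,2-dimethoxybenzene
Conditions: vinyl acetate (3 equiv), [Ir(cod)Cl]2 (2 mol%), Na2CO3 (0.6 equiv), PhMe, 100 °C
Reagents that add atoms: vinyl acetate, C=COC(C)=O
Why: Iridium-catalysed transfer vinylation (addition of the alcohol to coordinated vinyl acetate, then β-acetoxy elimination) forms the vinyl ether without breaking the C1–O bond, so both stereocentres are retained.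

Step 5
Reactants: 7 4-[(1S,2R)-2-(3,5-dimethoxyphenyl)-1-(ethenyloxy)but-3-en-1-yl]-1,2-dimethoxybenzene
Product: 8 (2S,3R)-2-(3,4-dimethoxyphenyl)-3-(3,5-dimethoxyphenyl)-2,3-dihydrofuran (trans)
Conditions: second-generation Grubbs catalyst (H2IMes)(PCy3)Cl2Ru=CHPh (5 mol%), 1,4-benzoquinone (10 mol%), PhMe, 70 °C; filtration through basic alumina
Reagents that add atoms: none
Why: Ring-closing metathesis of an olefinic enol ether, in which the ruthenium alkylidene loads on the monosubstituted alkene and closes on the vinyl ether with loss of ethene, forming ring B with the trans C2/C3 pair untouched while benzoquinone suppresses double-bond migration.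

Step 6
Reactants: 9 dimethyl 3-oxopentanedioate
Product: 11 methyl 4-hydroxy-2-oxo-2H-pyran-5-carboxylate, via methoxymethylidene diester 10 (not isolated)
Conditions: HC(OMe)3, Ac2O, 120 °C; then 2 M aq HCl, rt
Reagents that add atoms: trimethyl orthoformate, COC(OC)OC; water, O
Why: Orthoformate condensation at the active methylene (alkoxymethylenation), then acid hydrolysis of the enol ether and lactonisation of the resulting hydroxymethylene onto the distal ester, should give the 4-hydroxy-2-pyrone.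

Step 7
Reactants: 11 methyl 4-hydroxy-2-oxo-2H-pyran-5-carboxylate
Product: 12 methyl 2-oxo-4-(4-methylphenylsulfonyloxy)-2H-pyran-5-carboxylate
Conditions: TsCl, Et3N, CH2Cl2, 0 °C
Reagents that add atoms: 4-methylbenzenesulfonyl chloride, Cc1ccc(S(=O)(=O)Cl)cc1
Why: O-Sulfonylation of the acidic vinylogous-acid hydroxyl of a 4-hydroxy-2-pyrone.

Step 8
Reactants: 8 (2S,3R)-2-(3,4-dimethoxyphenyl)-3-(3,5-dimethoxyphenyl)-2,3-dihydrofuran; 12 methyl 2-oxo-4-(4-methylphenylsulfonyloxy)-2H-pyran-5-carboxylate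
Product: 15 methyl (2S,3S)-2-(3,4-dimethoxyphenyl)-3-(3,5-dimethoxyphenyl)-6-(4-methylphenylsulfonyloxy)-2,3-dihydro-1-benzofuran-5-carboxylate, via bridged lactone 13 (not isolated), via cis-fused diene 14 (not isolated)
Conditions: 12 (1.3 equiv), 2,6-di-tert-butylpyridine (0.2 equiv), PhMe, 90 °C, sealed tube; then DDQ (1.0 equiv), −20 °C
Reagents that add atoms: none
Why: Proposed new method: the enol ether C=C of 8 adds across C3 and C6 of pyrone 12 (LUMO lowered by the 5-ester and the 4-sulfonyloxy group) in an asynchronous inverse-demand (4+2) cycloaddition, its nucleophilic β-carbon (future C3a) bonding to pyrone C6, the Michael terminus of the ester, and its O-bearing carbon (future C7a) to pyrone C3; bridged lactone 13 then extrudes CO2 by retro-(4+2) to diene 14, from which DDQ abstracts hydride at C7a (or C3a) to give an arenium ion that loses the other ring-fusion proton. The closest known reaction is the cycloaddition of 2-pyrone-5-carboxylates with enol ethers followed by CO2 loss, where the diene normally aromatises by expelling the alcohol, so here dehydrogenation has to outrun that elimination. Ring A is closed by intermolecular (4+2) annulation onto the C=C bond of ring B, forming C3a–C4 and C7–C7a. No new stereocentre survives, since both ring-fusion centres become aromatic, so endo/exo and facial selectivity are irrelevant, and C2 and C3 are not involved and keep their trans relationship (the descriptor at C3 changes from R to S only through CIP priorities). The step needs regioselectivity, which the polarisation of both partners secures (ester para to O1, as in known coumalate–enol ether additions), and chemoselectivity for oxidation over loss of O1, which is addressed by running cycloaddition and CO2 loss under acid-free conditions buffered by the hindered pyridine. DDQ is added cold and in stoichiometric amount only after 8 is consumed, because it would aromatise the dihydrofuran itself and can attack the benzylic C2–H of the product on prolonged or warm exposure.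

Step 9
Reactants: 15 methyl (2S,3S)-2-(3,4-dimethoxyphenyl)-3-(3,5-dimethoxyphenyl)-6-(4-methylphenylsulfonyloxy)-2,3-dihydro-1-benzofuran-5-carboxylate
Product: 16 (2S,3S)-2-(3,4-dimethoxyphenyl)-3-(3,5-dimethoxyphenyl)-5-(hydroxymethyl)-2,3-dihydro-1-benzofuran-6-yl 4-methylbenzenesulfonate
Conditions: iBu2AlH (2.5 equiv), CH2Cl2, −78 °C; Rochelle salt work-up
Reagents that add atoms: none
Why: DIBAL-H reduction of the aryl methyl ester to the benzylic alcohol at low temperature, where the aryl sulfonate and aryl ethers are inert to the hydride.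

Step 10
Reactants: 16 (2S,3S)-2-(3,4-dimethoxyphenyl)-3-(3,5-dimethoxyphenyl)-5-(hydroxymethyl)-2,3-dihydro-1-benzofuran-6-yl 4-methylbenzenesulfonate
Product: 17 (2S,3S)-2-(3,4-dimethoxyphenyl)-3-(3,5-dimethoxyphenyl)-5-formyl-2,3-dihydro-1-benzofuran-6-yl 4-methylbenzenesulfonate
Conditions: activated MnO2 (excess), CH2Cl2, rt
Reagents that add atoms: none
Why: MnO2 oxidation is selective for benzylic alcohols and stops at the aldehyde.

Step 11
Reactants: 17 (2S,3S)-2-(3,4-dimethoxyphenyl)-3-(3,5-dimethoxyphenyl)-5-formyl-2,3-dihydro-1-benzofuran-6-yl 4-methylbenzenesulfonate; 18 diethyl (3,5-dimethoxybenzyl)phosphonate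
Product: 20 (2S,3S)-5-[(E)-2-(3,5-dimethoxyphenyl)ethenyl]-2-(3,4-dimethoxyphenyl)-3-(3,5-dimethoxyphenyl)-2,3-dihydro-1-benzofuran-6-ol, via stilbene tosylate 19 (not isolated)
Conditions: NaH, THF, 0 °C to rt; then KOH, MeOH/H2O, 65 °C; aq HCl work-up
Reagents that add atoms: none
Why: Horner–Wadsworth–Emmons olefination of the benzylic phosphonate anion should give the (E)-stilbene, and hydroxide attack at sulfur (S–O cleavage) then frees the C6 phenol without touching the methyl ethers or the non-acidic C2/C3 centres.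

Step 12
Reactants: 20 (2S,3S)-5-[(E)-2-(3,5-dimethoxyphenyl)ethenyl]-2-(3,4-dimethoxyphenyl)-3-(3,5-dimethoxyphenyl)-2,3-dihydro-1-benzofuran-6-ol
Product: 21 4-[(2S,3S)-3-(3,5-dihydroxyphenyl)-5-[(E)-2-(3,5-dihydroxyphenyl)ethenyl]-6-hydroxy-2,3-dihydro-1-benzofuran-2-yl]benzene-1,2-diol (target)
Conditions: BBr3 (12 equiv), CH2Cl2, −78 °C to rt; MeOH then H2O quench
Reagents that add atoms: none
Why: Exhaustive BBr3 ether cleavage (Lewis acid complexation, bromide SN2 at methyl) should free all six phenols; C2 and C3 carry no acidic hydrogens, and any reversible ionisation at C2 would re-close to the more stable trans ring.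

**Compound list**

1 | 3,5-dimethoxybenzaldehyde | COc1cc(C=O)cc(OC)c1 | starting material
2 | rac-1-(3,5-dimethoxyphenyl)prop-2-en-1-ol | C=CC(O)c1cc(OC)cc(OC)c1 | intermediate
3 | 2-[(2E)-3-(3,5-dimethoxyphenyl)prop-2-en-1-yl]-4,4,5,5-tetramethyl-1,3,2-dioxaborolane | CC1(C)OB(C/C=C/c2cc(OC)cc(OC)c2)OC1(C)C | intermediate
4 | 3,4-dimethoxybenzaldehyde (veratraldehyde) | COc1ccc(C=O)cc1OC | starting material
5 | 2-{[(1S,2R)-1-(3,4-dimethoxyphenyl)-2-(3,5-dimethoxyphenyl)but-3-en-1-yl]oxy}-4,4,5,5-tetramethyl-1,3,2-dioxaborolane | CC1(C)OB(O[C@H](c2ccc(OC)c(OC)c2)[C@H](C=C)c2cc(OC)cc(OC)c2)OC1(C)C | intermediate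
6 | (1S,2R)-1-(3,4-dimethoxyphenyl)-2-(3,5-dimethoxyphenyl)but-3-en-1-ol | O[C@H](c1ccc(OC)c(OC)c1)[C@H](C=C)c1cc(OC)cc(OC)c1 | intermediate
7 | 4-[(1S,2R)-2-(3,5-dimethoxyphenyl)-1-(ethenyloxy)but-3-en-1-yl]-1,2-dimethoxybenzene | C=CO[C@H](c1ccc(OC)c(OC)c1)[C@H](C=C)c1cc(OC)cc(OC)c1 | intermediate
8 | (2S,3R)-2-(3,4-dimethoxyphenyl)-3-(3,5-dimethoxyphenyl)-2,3-dihydrofuran (trans) | C1=CO[C@H](c2ccc(OC)c(OC)c2)[C@H]1c1cc(OC)cc(OC)c1 | intermediate
9 | dimethyl 3-oxopentanedioate | COC(=O)CC(=O)CC(=O)OC | starting material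
10 | dimethyl 2-(methoxymethylidene)-3-oxopentanedioate | COC=C(C(=O)OC)C(=O)CC(=O)OC | intermediate
11 | methyl 4-hydroxy-2-oxo-2H-pyran-5-carboxylate | COC(=O)C1=COC(=O)C=C1O | intermediate
12 | methyl 2-oxo-4-(4-methylphenylsulfonyloxy)-2H-pyran-5-carboxylate | COC(=O)C1=COC(=O)C=C1OS(=O)(=O)c1ccc(C)cc1 | intermediate
13 | bridged lactone: 2-oxabicyclo[2.2.2]oct-7-en-3-one carrying 8-CO2Me and 7-OTs, fused across C5–C6 to the (2S,3R)-2,3-diaryltetrahydrofuran ring (furan β-carbon on the O-bearing bridgehead); cis-fused, isomer mixture at the new centres | COC(=O)C1=C(OS(=O)(=O)c2ccc(C)cc2)C2C(=O)OC1C1C2O[C@H](c2ccc(OC)c(OC)c2)[C@H]1c1cc(OC)cc(OC)c1 | intermediate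
14 | methyl (2S,3R)-2-(3,4-dimethoxyphenyl)-3-(3,5-dimethoxyphenyl)-6-(4-methylphenylsulfonyloxy)-2,3,3a,7a-tetrahydro-1-benzofuran-5-carboxylate (cis-fused, isomer mixture at C3a/C7a) | COC(=O)C1=CC2C(C=C1OS(=O)(=O)c1ccc(C)cc1)O[C@H](c1ccc(OC)c(OC)c1)[C@H]2c1cc(OC)cc(OC)c1 | intermediate
15 | methyl (2S,3S)-2-(3,4-dimethoxyphenyl)-3-(3,5-dimethoxyphenyl)-6-(4-methylphenylsulfonyloxy)-2,3-dihydro-1-benzofuran-5-carboxylate (trans) | COC(=O)c1cc2c(cc1OS(=O)(=O)c1ccc(C)cc1)O[C@H](c1ccc(OC)c(OC)c1)[C@H]2c1cc(OC)cc(OC)c1 | intermediate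
16 | (2S,3S)-2-(3,4-dimethoxyphenyl)-3-(3,5-dimethoxyphenyl)-5-(hydroxymethyl)-2,3-dihydro-1-benzofuran-6-yl 4-methylbenzenesulfonate | OCc1cc2c(cc1OS(=O)(=O)c1ccc(C)cc1)O[C@H](c1ccc(OC)c(OC)c1)[C@H]2c1cc(OC)cc(OC)c1 | intermediate
17 | (2S,3S)-2-(3,4-dimethoxyphenyl)-3-(3,5-dimethoxyphenyl)-5-formyl-2,3-dihydro-1-benzofuran-6-yl 4-methylbenzenesulfonate | O=Cc1cc2c(cc1OS(=O)(=O)c1ccc(C)cc1)O[C@H](c1ccc(OC)c(OC)c1)[C@H]2c1cc(OC)cc(OC)c1 | intermediate
18 | diethyl (3,5-dimethoxybenzyl)phosphonate | CCOP(=O)(Cc1cc(OC)cc(OC)c1)OCC | starting material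
19 | (2S,3S)-5-[(E)-2-(3,5-dimethoxyphenyl)ethenyl]-2-(3,4-dimethoxyphenyl)-3-(3,5-dimethoxyphenyl)-2,3-dihydro-1-benzofuran-6-yl 4-methylbenzenesulfonate | COc1cc(OC)cc(/C=C/c2cc3c(cc2OS(=O)(=O)c2ccc(C)cc2)O[C@H](c2ccc(OC)c(OC)c2)[C@H]3c2cc(OC)cc(OC)c2)c1 | intermediate
20 | (2S,3S)-5-[(E)-2-(3,5-dimethoxyphenyl)ethenyl]-2-(3,4-dimethoxyphenyl)-3-(3,5-dimethoxyphenyl)-2,3-dihydro-1-benzofuran-6-ol | COc1cc(OC)cc(/C=C/c2cc3c(cc2O)O[C@H](c2ccc(OC)c(OC)c2)[C@H]3c2cc(OC)cc(OC)c2)c1 | intermediate
21 | 4-[(2S,3S)-3-(3,5-dihydroxyphenyl)-5-[(E)-2-(3,5-dihydroxyphenyl)ethenyl]-6-hydroxy-2,3-dihydro-1-benzofuran-2-yl]benzene-1,2-diol | Oc1cc(O)cc(/C=C/c2cc3c(cc2O)O[C@H](c2ccc(O)c(O)c2)[C@H]3c2cc(O)cc(O)c2)c1 | target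

**Step count**

Total: 12 steps. Longest linear sequence: 10 steps (1, 2, 3, 4, 5, 8, 9, 10, 11, 12); steps 6 and 7 make the pyrone branch.

**Steps most likely to fail**

1. Step 8 (proposed new method). After CO2 loss, the cis-fused diene may aromatise by expelling the ring oxygen from C7a, which opens ring B, before the oxidant is added. DDQ may also remove hydride from the benzylic C2–H of the product, flattening C2/C3 to a benzofuran. The fallback uses the known ketene acetal mode of the pyrone cycloaddition, in which aromatisation is by loss of an oxygen substituent and no oxidant is needed. It sets out from alcohol 6. Hydroboration–oxidation (9-BBN, then NaOH/H2O2) should give the 1,4-diol F1, and TEMPO/PhI(OAc)2 should oxidise the primary alcohol and lactonise to the trans-lactone F2. Enolisation and O-silylation (LDA, TBSCl, THF/DMPU, −78 °C) should give the cyclic silyl ketene acetal F3. Heating F3 with pyrone 12 in toluene (60–80 °C), then Et3N, should give cycloaddition with the same regiochemistry and CO2 loss; the extra silyloxy group on C7a, the better nucleofuge, then leaves as silanol. The fallback comes back to the route at 15.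

2. Step 12. BBr3 and the HBr it generates may ionise the benzylic C2–O1 bond (ring opening, scrambling at C2), protonate the stilbene (cationic addition or oligomerisation), or stop short of cleaving all six ethers. The fallback moves the Lewis acid step to a stage without the stilbene and finishes under base. It sets out from aldehyde 17. BBr3 (CH2Cl2, −78 to 0 °C) should give the tetraphenol aldehyde F4, and TBSCl/imidazole (DMF) its tetrakis(silyl ether) F5. Horner–Wadsworth–Emmons olefination (NaH, THF) with separately prepared diethyl [3,5-bis(tert-butyldimethylsilyloxy)benzyl]phosphonate F6 should give the hexasilylated stilbene tosylate F7. Degassed KOH in MeOH/THF should cleave the six aryl silyl ethers and the tosylate in one operation, and acidification returns to the route at 21.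

3. Step 5. The ruthenium carbene may be trapped by the vinyl ether as an unreactive alkoxycarbene so that turnover stalls, and ruthenium hydrides from catalyst decay may shift the ring double bond. The fallback replaces metathesis by lactol dehydration. It sets out from alcohol 6 and passes through diol F1 and lactone F2 as described under the first fallback. DIBAL-H (CH2Cl2, −78 °C) should give the lactol F8, and MsCl/Et3N (THF, −40 °C to reflux) should eliminate through the anomeric mesylate, as in glycal formation, returning to the route at 8.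

**Further compounds**

F1 | step 8 | (1S,2R)-1-(3,4-dimethoxyphenyl)-2-(3,5-dimethoxyphenyl)butane-1,4-diol | O[C@H](c1ccc(OC)c(OC)c1)[C@H](CCO)c1cc(OC)cc(OC)c1
F2 | step 8 | (4R,5S)-5-(3,4-dimethoxyphenyl)-4-(3,5-dimethoxyphenyl)dihydrofuran-2(3H)-one | O=C1O[C@H](c2ccc(OC)c(OC)c2)[C@@H](c2cc(OC)cc(OC)c2)C1
F3 | step 8 | tert-butyl{[(4R,5S)-5-(3,4-dimethoxyphenyl)-4-(3,5-dimethoxyphenyl)-4,5-dihydrofuran-2-yl]oxy}dimethylsilane | CC(C)(C)[Si](C)(C)OC1=C[C@H](c2cc(OC)cc(OC)c2)[C@@H](c2ccc(OC)c(OC)c2)O1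
F4 | step 12 | (2S,3S)-2-(3,4-dihydroxyphenyl)-3-(3,5-dihydroxyphenyl)-5-formyl-2,3-dihydro-1-benzofuran-6-yl 4-methylbenzenesulfonate | O=Cc1cc2c(cc1OS(=O)(=O)c1ccc(C)cc1)O[C@H](c1ccc(O)c(O)c1)[C@H]2c1cc(O)cc(O)c1
F5 | step 12 | (2S,3S)-2-[3,4-bis(tert-butyldimethylsilyloxy)phenyl]-3-[3,5-bis(tert-butyldimethylsilyloxy)phenyl]-5-formyl-2,3-dihydro-1-benzofuran-6-yl 4-methylbenzenesulfonate | O=Cc1cc2c(cc1OS(=O)(=O)c1ccc(C)cc1)O[C@H](c1ccc(O[Si](C)(C)C(C)(C)C)c(O[Si](C)(C)C(C)(C)C)c1)[C@H]2c1cc(O[Si](C)(C)C(C)(C)C)cc(O[Si](C)(C)C(C)(C)C)c1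
F6 | step 12 | diethyl [3,5-bis(tert-butyldimethylsilyloxy)benzyl]phosphonate | CCOP(=O)(Cc1cc(O[Si](C)(C)C(C)(C)C)cc(O[Si](C)(C)C(C)(C)C)c1)OCC
F7 | step 12 | (2S,3S)-5-{(E)-2-[3,5-bis(tert-butyldimethylsilyloxy)phenyl]ethenyl}-2-[3,4-bis(tert-butyldimethylsilyloxy)phenyl]-3-[3,5-bis(tert-butyldimethylsilyloxy)phenyl]-2,3-dihydro-1-benzofuran-6-yl 4-methylbenzenesulfonate | CC(C)(C)[Si](C)(C)Oc1cc(O[Si](C)(C)C(C)(C)C)cc(/C=C/c2cc3c(cc2OS(=O)(=O)c2ccc(C)cc2)O[C@H](c2ccc(O[Si](C)(C)C(C)(C)C)c(O[Si](C)(C)C(C)(C)C)c2)[C@H]3c2cc(O[Si](C)(C)C(C)(C)C)cc(O[Si](C)(C)C(C)(C)C)c2)c1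
F8 | step 5 | (4R,5S)-5-(3,4-dimethoxyphenyl)-4-(3,5-dimethoxyphenyl)tetrahydrofuran-2-ol (anomer mixture) | OC1O[C@H](c2ccc(OC)c(OC)c2)[C@@H](c2cc(OC)cc(OC)c2)C1
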